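The numbers in the tables were generated by integration for an exercise, and the scatter is random.

At early times the readings say little: the midnight run's 0 % product at 1.00 h lies inside a scatter of 0.5 percentage points. We therefore read each run at its last point.

| flask | solid substrate | free catalyst | remark | time |
|---|---|---|---|---|
| midnight | 0.0050 M | 21 µM | run made earlier |  |
| noon | 0.0075 M | 21 µM | run made earlier |  |
| summer | 0.010 M | 32 µM | run made earlier |  |
| flask | 0.010 M | 21 µM |  | 25 h |

| run | time / h | product / % | crystals / % |
|---|---|---|---|
| midnight | 1.00 | 0 | 0.1 |
| midnight | 3.00 | 1.5 | 0.1 |
| midnight | 5.00 | 2.0 | 0 |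
| midnight | 8.00 | 3.6 | 0 |
| midnight | 12.0 | 5.6 | 0 |
| midnight | 15.0 | 8.3 | 0 |
| noon | 2.50 | 1.1 | 0 |
| noon | 5.00 | 1.7 | 0 |
| noon | 8.00 | 2.5 | 0 |
| noon | 10.0 | 3.4 | 0.4 |
| noon | 12.0 | 2.9 | 0 |
| noon | 15.0 | 5.5 | 0.1 |
| summer | 1.33 | 0.2 | 0 |
| summer | 2.50 | 1.2 | 0 |
| summer | 4.00 | 1.9 | 0 |
| summer | 8.00 | 3.3 | 0.1 |
| summer | 15.0 | 6.4 | 0 |

(readings scatter by 0.5 percentage points)

- amounts and yields of product count crystals too
- given per volume of solution although it is solid: solid substrate, crystals
- what may be going on: starting material + free catalyst <-> catalyst intermediate; catalyst intermediate -> free catalyst + product; solid substrate <-> starting material; crystals <-> product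
- at the start none of the solid substrate is in solution
- starting material means what is dissolved; the solid is not counted in it

* the product and crystals together standing at 25 h, as a percentage of the solid substrate charged
* concentration of starting material in solution at 25 h, in percent of saturation

Per hour, each catalyst charged made 1.32 /h product in the midnight run, 1.31 /h in the noon run and 1.33 /h in the summer run. As read from these scattered readings, this turnover frequency follows the catalyst and is zero order in the charge. So two times remain for the flask. One is the time asked, 25 h. The other is the drain time, the charge divided by the catalyst's hourly output, 361 h. Their ratio is the fraction made, and we reckon 6.93 %. The asked time is far shorter than the drain time, so we expect solid to remain. The like turnover at the two charges of the midnight and noon runs points to a solution near saturation.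

The forecast, lower than our figure, says 6.3 % (5.5 % to 7.3 %) and 97 % of saturation (80 % to 100 %): “Zero order in charge suggests solid remains and keeps the solution saturated”.

The flask gives 6.64 %, with the solution at 97.0 % of saturation.

    starting material + free catalyst ⇌ catalyst intermediate (K = 250 /M, k = 2.40 /M/s)
    catalyst intermediate → free catalyst + product (k = 0.00480 /s)
    solid substrate ⇌ starting material, rate k3*(cs3 - [starting material]) while solid is left; crystals form when [starting material] > cs3 (solubility = 0.500 mM, k = 5.00 × 10⁻⁴ /s)
    crystals ⇌ product, rate k4*(cs4 - [product]) while solid is left; crystals form when [product] > cs4 (solubility = 3.40 mM, k = 8.60 × 10⁻⁴ /s)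

In the flask, solid substrate dissolved first: 47 % of its turnover was done by 2.50 h, when starting material stood at 4.80 % of the charge. That level held to 25.0 h while the catalyst ran with 92.5 % of itself free, solid substrate fell to 88.5 % and crystals stayed at 0 %. For 250 h the drain time gives 69.3 %. The flask left that long holds 67.7 % of product and crystals together, crystals being 33.6 % of the charge, with solid substrate at 27.4 %.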